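**Strategy.** The route rests on cutting the C1–C14 bond of the 14-membered carbocycle. The feature used is the C14 carbinol flanked by the exocyclic C1=CH2 methylidene, a 2-substituted allylic alcohol and hence the retron of a reductive union between an aldehyde and the substituted carbon of a 1-alkyne. One nickel-catalysed reductive ynal coupling should make that bond, the methylidene, the ring and the C14 stereocentre, delivered as a silyl ether distinct from those on the C9 and C20 oxygens. The precursor is an open-chain C1–C14 ynal (terminal alkyne at C1, aldehyde at C14, 8R,9S in place), assembled by a catalytic anti-allylboration that joins a geranyl-derived allylboronate to a butynediol-derived enal.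

Key step: step 13

Locants: the ring numbering of the target is kept for open-chain intermediates. C1 bears the methylidene, C4=C5 carries the methyl on C5, C8 the isopropenyl group, C9 and C14 are the oxygenated ring carbons, C10=C11 carries C20 (the CH2O carbon) on C11.

Design remark: the primary C20 oxygen is carried as a tert-butyldimethylsilyl ether and the C9 oxygen as a triethylsilyl ether. Both come off together in step 14, while the C14 triisopropylsilyl ether made in step 13 stays.

Assumption: the sense of induction of the chiral carbene in step 13 cannot be predicted with confidence. The (4S,5S) salt is written, and its (4R,5R) antipode is meant if the opposite sense is required. In step 9 the R acid is taken as the antipode that the accepted hydrogen-bonding model assigns to Re-face attack on the enal.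

**Fragment A (steps 1–4)**

Step 1
Reactants: 1 geranyl bromide [(2E)-1-bromo-3,7-dimethylocta-2,6-diene]; 2 1-(trimethylsilyl)propyne
Product: 4 trimethyl[(5E)-6,10-dimethylundeca-5,9-dien-1-yn-1-yl]silane, via 3-lithio-1-(trimethylsilyl)propyne 3 (not isolated)
Conditions: 2, n-BuLi, THF, −78 to −20 °C; then 1, −78 °C to rt
Reagents that add atoms: none
Why: SN2 alkylation of a propargyllithium, in which the lithio derivative of the silylpropyne attacks the primary allylic bromide through its propargylic carbon, the silyl group blocking the alkyne terminus and the E-trisubstituted alkene staying untouched.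

Step 2
Reactants: 4 trimethyl[(5E)-6,10-dimethylundeca-5,9-dien-1-yn-1-yl]silane
Product: 5 (2E,6E)-2,6-dimethyl-11-(trimethylsilyl)undeca-2,6-dien-10-yn-1-ol
Conditions: SeO2 (cat.), t-BuOOH, salicylic acid (cat.), CH2Cl2, 0 °C to rt, stopped at partial conversion
Reagents that add atoms: selenium dioxide, O=[Se]=O (oxygen atom; regenerated by tert-butyl hydroperoxide, CC(C)(C)OO)
Why: Sharpless catalytic SeO2 allylic oxidation (ene reaction then [2,3]-sigmatropic shift) should be selective for the E-methyl of the most accessible, terminal isopropylidene alkene, and stopping short of full conversion limits over-oxidation to the enal.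

Step 3
Reactants: 5 (2E,6E)-2,6-dimethyl-11-(trimethylsilyl)undeca-2,6-dien-10-yn-1-ol
Product: 7 [(5E,9E)-11-chloro-6,10-dimethylundeca-5,9-dien-1-yn-1-yl]trimethylsilane, via allylic mesylate 6 (not isolated)
Conditions: MsCl, 2,4,6-collidine, LiCl, DMF, 0 °C
Reagents that add atoms: lithium chloride, [Li+].[Cl-]
Why: Collington–Meyers chlorination, in which the mesylate formed in the flask is displaced by chloride in an SN2 reaction at the primary allylic carbon without allylic transposition or loss of the E geometry.

Step 4
Reactants: 7 [(5E,9E)-11-chloro-6,10-dimethylundeca-5,9-dien-1-yn-1-yl]trimethylsilane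
Product: 8 2-[(2E,6E)-2,6-dimethyl-11-(trimethylsilyl)undeca-2,6-dien-10-yn-1-yl]-4,4,5,5-tetramethyl-1,3,2-dioxaborolane
Conditions: B2pin2, Pd2(dba)3 (cat.), THF, 60 °C
Reagents that add atoms: bis(pinacolato)diboron, CC1(C)OB(OC1(C)C)B1OC(C)(C)C(C)(C)O1
Why: Palladium-catalysed Miyaura-type borylation of an allylic chloride, in which the π-allylpalladium is borylated at its unhindered CH2 terminus and the E geometry should be kept because syn–anti exchange would need a σ-allyl at the more substituted carbon.

**Fragment B (steps 5–8)**

Step 5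
Reactants: 9 but-2-yne-1,4-diol
Product: 10 4-[(tert-butyldimethylsilyl)oxy]but-2-yn-1-ol
Conditions: TBSCl (1 equiv), imidazole, excess 9, DMF, 0 °C
Reagents that add atoms: tert-butyldimethylsilyl chloride, CC(C)(C)[Si](C)(C)Cl
Why: Statistical monosilylation of a symmetric diol, biased to the mono-ether by an excess of the cheap diol, which is washed out with water.

Step 6
Reactants: 10 4-[(tert-butyldimethylsilyl)oxy]but-2-yn-1-ol
Product: 12 (2Z)-4-[(tert-butyldimethylsilyl)oxy]-3-iodobut-2-en-1-ol, via cyclic vinylalanate 11 (not isolated)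
Conditions: NaAlH2(OCH2CH2OMe)2, THF, 0 °C to rt; then I2, THF, −78 °C
Reagents that add atoms: iodine, II
Why: Hydroxyl-directed trans-hydroalumination of the propargylic alcohol places hydride on C2 and aluminium on C3 within a five-membered oxa-alumina ring, and iodinolysis of the C–Al bond with retention gives the Z-iodoalkene (CH2OH cis to iodine).

Step 7
Reactants: 12 (2Z)-4-[(tert-butyldimethylsilyl)oxy]-3-iodobut-2-en-1-ol; 13 allyl benzoate
Product: 15 (4E)-4-{[(tert-butyldimethylsilyl)oxy]methyl}-6-hydroxyhex-4-en-1-yl benzoate, via B-alkyl-9-BBN adduct 14 (not isolated)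
Conditions: 13, 9-BBN-H, THF, 0 °C to rt; then 12, Pd(dppf)Cl2 (cat.), AsPh3, Cs2CO3, DMF–H2O, rt
Reagents that add atoms: none
Why: B-alkyl Suzuki–Miyaura coupling, in which 9-BBN hydroborates the allyl ester at its terminal carbon and the alkyl group is transferred to the vinyl iodide with retention of alkene geometry, so that the new chain (C12–C14) is cis to CH2OH and the silyloxymethyl group (C20) trans to it.

Step 8
Reactants: 15 (4E)-4-{[(tert-butyldimethylsilyl)oxy]methyl}-6-hydroxyhex-4-en-1-yl benzoate
Product: 16 (4E)-4-{[(tert-butyldimethylsilyl)oxy]methyl}-6-oxohex-4-en-1-yl benzoate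
Conditions: MnO2, CH2Cl2, rt
Reagents that add atoms: none
Why: Chemoselective MnO2 oxidation of the allylic alcohol to the enal under neutral conditions that leave the alkene geometry, the silyl ether and the benzoate intact.

**Union and seco ynal (steps 9–12)**

Step 9
Reactants: 8 allylboronate (pinacol ester from step 4); 16 enal (from step 8)
Product: 18 open-chain (8R,9S) C9 alcohol carrying the C1 alkyne capped by SiMe3 plus the C20 tert-butyldimethylsilyl ether plus the C14 benzoate, via pinacol borate ester 17 (not isolated)
Conditions: (R)-3,3′-bis(2,4,6-triisopropylphenyl)-1,1′-binaphthyl-2,2′-diyl hydrogen phosphate (5 mol%), 4 Å MS, toluene, −30 °C; aq. NaHCO3 work-up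
Reagents that add atoms: none
Why: Chiral-phosphoric-acid-catalysed allylboration through a closed six-membered chair transition state, in which the E γ-substituent of the boronate sits equatorial and gives the 8,9-anti relationship while the catalyst, hydrogen-bonded to a boronate oxygen and to the formyl hydrogen, should expose the Re face of the enal, so that 8R and 9S are set together and the isopropenyl group arises by allylic transposition.

Step 10
Reactants: 18 open-chain (8R,9S) C9 alcohol
Product: 19 C9 triethylsilyl ether of 18
Conditions: TESOTf, 2,6-lutidine, CH2Cl2, −78 °C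
Reagents that add atoms: triethylsilyl trifluoromethanesulfonate, CC[Si](CC)(CC)OS(=O)(=O)C(F)(F)F
Why: Standard silylation of a hindered secondary alcohol with a silyl triflate and a hindered base at low temperature, which touches neither the benzoate nor the other silyl groups.

Step 11
Reactants: 19 C9 triethylsilyl ether
Product: 20 (8R,9S) alkynol with free C1 alkyne, C9 triethylsilyl ether, C20 tert-butyldimethylsilyl ether and C14 primary alcohol
Conditions: K2CO3, MeOH, rt
Reagents that add atoms: none
Why: Base-catalysed methanolysis removes the benzoate by transesterification and cleaves the alkynyl C–Si bond in the same operation, while the secondary triethylsilyl and primary tert-butyldimethylsilyl ethers are stable to K2CO3 in methanol.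

Step 12
Reactants: 20 (8R,9S) alkynol
Product: 21 seco ynal (terminal alkyne at C1, aldehyde at C14, C9 triethylsilyl ether, C20 tert-butyldimethylsilyl ether)
Conditions: Dess–Martin periodinane, NaHCO3, CH2Cl2, 0 °C to rt
Reagents that add atoms: none
Why: Dess–Martin oxidation of the primary alcohol to the aldehyde under buffered, non-epimerising conditions tolerated by the terminal alkyne, the alkenes and the silyl ethers.

**Ring closure and endgame (steps 13–16)**

Step 13
Reactants: 21 seco ynal; 22 triisopropylsilane
Product: 23 (4E,8R,9S,10E,14R) macrocycle with C1 methylidene, C9 triethylsilyl ether, C20 tert-butyldimethylsilyl ether and C14 triisopropylsilyl ether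
Conditions: Ni(cod)2 (20 mol%), (4S,5S)-1,3-bis(2,6-diisopropylphenyl)-4,5-diphenyl-4,5-dihydroimidazolium tetrafluoroborate (20 mol%), KOt-Bu (20 mol%), 22 (3 equiv), THF, rt, 21 added slowly to 0.005 M
Reagents that add atoms: triisopropylsilane (22), CC(C)[SiH](C(C)C)C(C)C
Why: Zerovalent nickel carrying the bulky carbene binds the C1 alkyne and the C14 aldehyde of 21 and undergoes oxidative cyclisation to an oxanickelacyclopentene in which C14 is bonded to the substituted alkyne carbon C1, the small alkyne substituent (H) being forced onto the carbon next to nickel and its large ligand; σ-bond metathesis of the Ni–O bond with 22 and C–H reductive elimination then release the C14 silyl ether and the C1 methylidene and return the catalyst. The closest known reaction type is the nickel–N-heterocyclic carbene–silane reductive macrocyclisation of terminal ynals, in which a small carbene gives the endocyclic E-alkene and a bulky one the exocyclic methylidene. The 14-membered ring (C1–C14) closes by direct end-to-end cyclisation in the exo mode with respect to the alkyne, the terminal alkyne carbon ending outside the ring. C14 is created in the C–C bond-forming oxidative cyclisation, and its configuration is to be controlled by the C2-symmetric chiral carbene on nickel (catalyst control), because C8 and C9 are too remote to be relied on. The step needs exo regioselectivity, ring closure in preference to oligomerisation, and reaction at the alkyne only: the unsubstituted alkyne terminus together with the bulky ligand and silane secures the first, high dilution helped by the two ring alkenes as turn elements (E C4=C5; C10=C11 holding C9 and C12 cis) the second, and the substrate design the third, since every oxygen is a silyl ether, no allylic ester or halide is present and all alkenes are tri- or 1,1-disubstituted.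

Step 14
Reactants: 23 macrocyclic tris-silyl ether
Product: 24 (4E,8R,9S,10E,14R) C9,C20-diol with the C14 triisopropylsilyl ether retained
Conditions: HF·pyridine, pyridine, THF, 0 °C to rt
Reagents that add atoms: none
Why: Buffered HF·pyridine should cleave the secondary triethylsilyl and the primary tert-butyldimethylsilyl ether far faster than the hindered secondary triisopropylsilyl ether, in line with the usual order of silyl ether lability.

Step 15
Reactants: 24 C9,C20-diol
Product: 25 C9,C20-diacetate C14 triisopropylsilyl ether
Conditions: Ac2O, pyridine, DMAP (cat.), CH2Cl2, 0 °C to rt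
Reagents that add atoms: acetic anhydride, CC(=O)OC(C)=O
Why: Standard DMAP-catalysed acetylation of the primary and the secondary allylic alcohol, the C14 oxygen remaining masked as its silyl ether.

Step 16
Reactants: 25 diacetate silyl ether
Product: 26 target CNP0077636.1
Conditions: TBAF, AcOH (1:1), THF, 0 °C to rt
Reagents that add atoms: none
Why: Fluoride cleavage of the triisopropylsilyl ether, buffered with acetic acid so that the liberated alkoxide cannot cleave or shift the acetates, frees the C14 alcohol without touching any stereocentre.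

**Compound list**

1 | geranyl bromide, (2E)-1-bromo-3,7-dimethylocta-2,6-diene | CC(C)=CCC/C(C)=C/CBr | starting material
2 | 1-(trimethylsilyl)propyne | CC#C[Si](C)(C)C | starting material
3 | 3-lithio-1-(trimethylsilyl)propyne | [Li]CC#C[Si](C)(C)C | intermediate (not isolated)
4 | trimethyl[(5E)-6,10-dimethylundeca-5,9-dien-1-yn-1-yl]silane | C[Si](C)(C)C#CCC/C=C(\C)CCC=C(C)C | intermediate
5 | (2E,6E)-2,6-dimethyl-11-(trimethylsilyl)undeca-2,6-dien-10-yn-1-ol | C[Si](C)(C)C#CCC/C=C(\C)CC/C=C(\C)CO | intermediate
6 | (2E,6E)-2,6-dimethyl-11-(trimethylsilyl)undeca-2,6-dien-10-yn-1-yl methanesulfonate | C[Si](C)(C)C#CCC/C=C(\C)CC/C=C(\C)COS(C)(=O)=O | intermediate (not isolated)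
7 | [(5E,9E)-11-chloro-6,10-dimethylundeca-5,9-dien-1-yn-1-yl]trimethylsilane | C[Si](C)(C)C#CCC/C=C(\C)CC/C=C(\C)CCl | intermediate
8 | 2-[(2E,6E)-2,6-dimethyl-11-(trimethylsilyl)undeca-2,6-dien-10-yn-1-yl]-4,4,5,5-tetramethyl-1,3,2-dioxaborolane | C[Si](C)(C)C#CCC/C=C(\C)CC/C=C(\C)CB1OC(C)(C)C(C)(C)O1 | intermediate
9 | but-2-yne-1,4-diol | OCC#CCO | starting material
10 | 4-[(tert-butyldimethylsilyl)oxy]but-2-yn-1-ol | OCC#CCO[Si](C)(C)C(C)(C)C | intermediate
11 | sodium cyclic vinylalanate (aluminium bonded to O1 and C3 in a five-membered ring, hydride on C2, two 2-methoxyethoxide ligands) | [Na+].COCCO[Al-]1(OCCOC)OCC=C1CO[Si](C)(C)C(C)(C)C | intermediate (not isolated)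
12 | (2Z)-4-[(tert-butyldimethylsilyl)oxy]-3-iodobut-2-en-1-ol | OC/C=C(\I)CO[Si](C)(C)C(C)(C)C | intermediate
13 | allyl benzoate | C=CCOC(=O)c1ccccc1 | starting material
14 | 3-(9-borabicyclo[3.3.1]nonan-9-yl)propyl benzoate | O=C(OCCCB1C2CCCC1CCC2)c1ccccc1 | intermediate (not isolated)
15 | (4E)-4-{[(tert-butyldimethylsilyl)oxy]methyl}-6-hydroxyhex-4-en-1-yl benzoate | OC/C=C(/CO[Si](C)(C)C(C)(C)C)CCCOC(=O)c1ccccc1 | intermediate
16 | (4E)-4-{[(tert-butyldimethylsilyl)oxy]methyl}-6-oxohex-4-en-1-yl benzoate | O=C/C=C(/CO[Si](C)(C)C(C)(C)C)CCCOC(=O)c1ccccc1 | intermediate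
17 | pinacol borate ester of alcohol 18 (C9–O–Bpin) | C[Si](C)(C)C#CCC/C=C(\C)CC[C@H](C(=C)C)[C@@H](OB1OC(C)(C)C(C)(C)O1)/C=C(/CO[Si](C)(C)C(C)(C)C)CCCOC(=O)c1ccccc1 | intermediate (not isolated)
18 | open-chain (4E,8R,9S,10E) C9 alcohol: SiMe3-capped C1 alkyne, C8 isopropenyl, C20 O-TBS, C14 benzoate | C[Si](C)(C)C#CCC/C=C(\C)CC[C@H](C(=C)C)[C@@H](O)/C=C(/CO[Si](C)(C)C(C)(C)C)CCCOC(=O)c1ccccc1 | intermediate
19 | C9 triethylsilyl ether of 18 | C[Si](C)(C)C#CCC/C=C(\C)CC[C@H](C(=C)C)[C@@H](O[Si](CC)(CC)CC)/C=C(/CO[Si](C)(C)C(C)(C)C)CCCOC(=O)c1ccccc1 | intermediate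
20 | open-chain (4E,8R,9S,10E) alkynol: terminal C1 alkyne, C9 O-TES, C20 O-TBS, C14 primary alcohol | C#CCC/C=C(\C)CC[C@H](C(=C)C)[C@@H](O[Si](CC)(CC)CC)/C=C(/CO[Si](C)(C)C(C)(C)C)CCCO | intermediate
21 | seco ynal: terminal C1 alkyne, C14 aldehyde, (4E,8R,9S,10E), C9 O-TES, C20 O-TBS | C#CCC/C=C(\C)CC[C@H](C(=C)C)[C@@H](O[Si](CC)(CC)CC)/C=C(/CO[Si](C)(C)C(C)(C)C)CCC=O | intermediate
22 | triisopropylsilane | CC(C)[SiH](C(C)C)C(C)C | starting material
23 | (4E,8R,9S,10E,14R) 14-membered carbocycle: C1 methylidene, C9 O-TES, C20 O-TBS, C14 O-TIPS | C=C1CC/C=C(\C)CC[C@H](C(=C)C)[C@@H](O[Si](CC)(CC)CC)/C=C(/CO[Si](C)(C)C(C)(C)C)CC[C@H]1O[Si](C(C)C)(C(C)C)C(C)C | intermediate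
24 | (4E,8R,9S,10E,14R) C9,C20-diol, C14 O-TIPS | C=C1CC/C=C(\C)CC[C@H](C(=C)C)[C@@H](O)/C=C(/CO)CC[C@H]1O[Si](C(C)C)(C(C)C)C(C)C | intermediate
25 | (4E,8R,9S,10E,14R) C9,C20-diacetate, C14 O-TIPS | C=C1CC/C=C(\C)CC[C@H](C(=C)C)[C@@H](OC(C)=O)/C=C(/COC(C)=O)CC[C@H]1O[Si](C(C)C)(C(C)C)C(C)C | intermediate
26 | CNP0077636.1: (4E,8R,9S,10E,14R)-9-acetoxy-11-(acetoxymethyl)-14-hydroxy-5-methyl-1-methylidene-8-(prop-1-en-2-yl)cyclotetradeca-4,10-diene (route locants) | C=C1CC/C=C(\C)CC[C@H](C(=C)C)[C@@H](OC(C)=O)/C=C(/COC(C)=O)CC[C@H]1O | target

**Count and risks**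

Total steps: 16. Longest linear sequence: 12 (steps 1–4, then 9–16). Fragment B takes steps 5–8.

Steps most likely to fail:

1. Step 13. The aldehyde faces may be discriminated poorly in the oxidative cyclisation, because the chiral carbene has to override whatever bias the remote C8/C9 centres and the ring conformation impose. Oligomerisation or direct silane reduction of the aldehyde may also compete with ring closure. Fallback, setting out from 21 and returning at 26: the ring closure is run without regard to C14 (racemic carbene salt), which should give 23 together with the 14-epi silyl ether F1. The mixture is taken through steps 14–16 unchanged, giving 24 with the 14-epi diol F2, 25 with the 14-epi diacetate F3, and 26 with the 14-epi alcohol F4. Oxidation of the 26/F4 mixture (Dess–Martin periodinane, NaHCO3, CH2Cl2) converges both epimers on the α-methylene ketone F5. Reduction of F5 with (S)-2-methyl-CBS-oxazaborolidine and catecholborane (toluene, −78 °C), in which the C1 alkenyl branch acts as the large group, should deliver the 14R alcohol under reagent control and so return to 26.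

2. Step 9. Enantiofacial control by the phosphoric acid may be incomplete, or turnover slow, with a β,β-disubstituted enal and a trisubstituted allylboronate. Acid-promoted E/Z drift of the enal, or Z-boronate carried over from step 4, would erode the C10=C11 geometry or the anti relationship. Fallback, setting out from 7 and 16 and returning at 18: a Nozaki–Hiyama-type allylation in which chloride 7 is converted by CrCl2, complexed with a chiral oxazoline–sulfonamide ligand (THF, rt), into an allylchromium reagent that adds to enal 16 through its γ-carbon. This mode is anti-selective irrespective of allyl geometry, and the ligand antipode is chosen for the Re face, so that aqueous work-up should give 18 directly.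

3. Step 2. The ene oxidation may compete at the C6 methylene flanking the inner C4=C5 alkene or at the propargylic position, and over-oxidation to the enal may occur. Fallback, setting out from 2 (as its lithio derivative 3) and returning at 5: the order is reversed so that the oxidation is done where the inner alkene is deactivated. Purchased geranyl acetate F6 is oxidised (SeO2 cat., t-BuOOH, CH2Cl2) to (2E,6E)-8-hydroxygeranyl acetate F7, the allylic acetate switching off the C2=C3 alkene. Silylation (TBSCl, imidazole, DMF) gives the silyl ether acetate F8, and methanolysis (K2CO3, MeOH) the allylic alcohol F9. Mesylation and displacement (MsCl, Et3N, CH2Cl2; then LiBr, THF) give, through the allylic mesylate F10, the allylic bromide F11. Alkylation of 3 (THF, −78 °C) gives the silyl ether F12, and CSA-catalysed methanolysis (MeOH, 0 °C), which leaves the alkynylsilane alone, returns 5.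

**Further compounds**

F1 | step 13 | 14-epi silyl ether (14S epimer of 23) | C=C1CC/C=C(\C)CC[C@H](C(=C)C)[C@@H](O[Si](CC)(CC)CC)/C=C(/CO[Si](C)(C)C(C)(C)C)CC[C@@H]1O[Si](C(C)C)(C(C)C)C(C)C
F2 | step 13 | 14-epi diol (14S epimer of 24) | C=C1CC/C=C(\C)CC[C@H](C(=C)C)[C@@H](O)/C=C(/CO)CC[C@@H]1O[Si](C(C)C)(C(C)C)C(C)C
F3 | step 13 | 14-epi diacetate (14S epimer of 25) | C=C1CC/C=C(\C)CC[C@H](C(=C)C)[C@@H](OC(C)=O)/C=C(/COC(C)=O)CC[C@@H]1O[Si](C(C)C)(C(C)C)C(C)C
F4 | step 13 | 14-epi alcohol (14S epimer of 26) | C=C1CC/C=C(\C)CC[C@H](C(=C)C)[C@@H](OC(C)=O)/C=C(/COC(C)=O)CC[C@@H]1O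
F5 | step 13 | α-methylene ketone (C14 ketone of 26) | C=C1CC/C=C(\C)CC[C@H](C(=C)C)[C@@H](OC(C)=O)/C=C(/COC(C)=O)CCC1=O
F0 | step 9 | none | none
F6 | step 2 | geranyl acetate | CC(C)=CCC/C(C)=C/COC(C)=O
F7 | step 2 | (2E,6E)-8-hydroxy-3,7-dimethylocta-2,6-dien-1-yl acetate | OC/C(C)=C/CC/C(C)=C/COC(C)=O
F8 | step 2 | (2E,6E)-8-[(tert-butyldimethylsilyl)oxy]-3,7-dimethylocta-2,6-dien-1-yl acetate | CC(C)(C)[Si](C)(C)OC/C(C)=C/CC/C(C)=C/COC(C)=O
F9 | step 2 | (2E,6E)-8-[(tert-butyldimethylsilyl)oxy]-3,7-dimethylocta-2,6-dien-1-ol | CC(C)(C)[Si](C)(C)OC/C(C)=C/CC/C(C)=C/CO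
F10 | step 2 | (2E,6E)-8-[(tert-butyldimethylsilyl)oxy]-3,7-dimethylocta-2,6-dien-1-yl methanesulfonate | CC(C)(C)[Si](C)(C)OC/C(C)=C/CC/C(C)=C/COS(C)(=O)=O
F11 | step 2 | tert-butyl{[(2E,6E)-8-bromo-2,6-dimethylocta-2,6-dien-1-yl]oxy}dimethylsilane | CC(C)(C)[Si](C)(C)OC/C(C)=C/CC/C(C)=C/CBr
F12 | step 2 | tert-butyldimethylsilyl ether of 5 | CC(C)(C)[Si](C)(C)OC/C(C)=C/CC/C(C)=C/CCC#C[Si](C)(C)C
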